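**Retrosynthetic overview**

1. Numbering: ring A has C1 (CO2H), C2 (OH), C3 (prenyl), C6 (O-aryl); ring B has C1' (ether oxygen), C2' (OH), C4' (CH3), C6' (CH2OH). The strategy rests on ring B, where C1' carries the ether oxygen between C2'-OH and C6'-CH2OH and C4'-CH3 completes a 1,3,5 pattern.
2. C6'-CH2OH is taken back to a C6' ethyl ester, reduced in the last step beside the ring A carboxylate.
3. Ring B is cut at C1'–C6' and C3'–C4' into the C1'–C2'–C3' unit of a ring A aryloxyacetone and the C6'–C5'–C4' unit of ethyl 2,4-dioxopentanoate ([3+3] double aldol condensation). The ether oxygen is therefore attached earlier by alkylation at an sp3 carbon, and no aryl–oxygen coupling is needed.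
4. The aryloxyacetone comes from allyl 2,6-dihydroxybenzoate: one hydroxyl becomes the reverse-prenyl ether and is rearranged (Claisen) to C3-prenyl/C2-OH, the other is alkylated with chloroacetone.
5. Ring order: ring A is bought intact; ring B is the only ring formed, in step 7.

Key step: step 7

Remark on the chemistry: the target has no stereocentre, and the C2 hydroxyl of ring A, free from step 5 on, is assumed inert in steps 6–8 (as phenol or phenoxide), so no protecting group is placed on it.

**Route**

Step 1
Reactants: 1 2,6-dihydroxybenzoic acid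
Product: 2 prop-2-en-1-yl 2,6-dihydroxybenzoate
Conditions: allyl bromide, KHCO3, DMF, rt
Reagents that add atoms: allyl bromide, C=CCBr
Why: SN2 esterification of the carboxylate; hydrogencarbonate should deprotonate only the strongly acidic carboxyl group, so the two chelated phenols stay protonated and are not alkylated.

Step 2
Reactants: 2 prop-2-en-1-yl 2,6-dihydroxybenzoate; 3 3-chloro-3-methylbut-1-yne
Product: 4 prop-2-en-1-yl 2-hydroxy-6-[(2-methylbut-3-yn-2-yl)oxy]benzoate
Conditions: DBU, CuCl2·2H2O (cat.), MeCN, 0 °C to rt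
Reagents that add atoms: none
Why: Copper-catalysed propargylic etherification of a phenoxide with a tertiary propargyl chloride is the usual way to aryl 1,1-dimethylpropargyl ethers, and the symmetric diol should stop at the mono-ether because the remaining hydroxyl is then tightly hydrogen-bonded to the ester carbonyl.

Step 3
Reactants: 4 prop-2-en-1-yl 2-hydroxy-6-[(2-methylbut-3-yn-2-yl)oxy]benzoate; 5 chloroacetone
Product: 6 prop-2-en-1-yl 2-[(2-methylbut-3-yn-2-yl)oxy]-6-(2-oxopropoxy)benzoate
Conditions: K2CO3, KI (cat.), acetone, reflux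
Reagents that add atoms: none
Why: Williamson ether synthesis at the sp3 carbon of an activated alpha-halo ketone (Finkelstein-assisted); carbonate should form the phenoxide but not the ketone enolate, so Dieckmann-type closure onto the ester is not expected.

Step 4
Reactants: 6 prop-2-en-1-yl 2-[(2-methylbut-3-yn-2-yl)oxy]-6-(2-oxopropoxy)benzoate
Product: 7 prop-2-en-1-yl 2-[(2-methylbut-3-en-2-yl)oxy]-6-(2-oxopropoxy)benzoate
Conditions: H2 (1 atm), Pd/CaCO3 poisoned with Pb(OAc)2, quinoline, EtOAc, rt
Reagents that add atoms: none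
Why: Lindlar semi-hydrogenation; the terminal alkyne binds to the poisoned palladium surface far more strongly than the alkene formed or the allyl ester, so uptake should stop at the 1,1-dimethylallyl ether.

Step 5
Reactants: 7 prop-2-en-1-yl 2-[(2-methylbut-3-en-2-yl)oxy]-6-(2-oxopropoxy)benzoate
Product: 8 prop-2-en-1-yl 2-hydroxy-3-(3-methylbut-2-en-1-yl)-6-(2-oxopropoxy)benzoate
Conditions: PhNEt2, 130 °C
Reagents that add atoms: none
Why: Aromatic Claisen rearrangement ([3,3]-sigmatropic shift) of the aryl 1,1-dimethylallyl ether to the only free ortho carbon (C3) should deliver the linear prenyl group and, after tautomerisation, the C2 phenol.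

Step 6
Reactants: 8 prop-2-en-1-yl 2-hydroxy-3-(3-methylbut-2-en-1-yl)-6-(2-oxopropoxy)benzoate
Product: 9 2-hydroxy-3-(3-methylbut-2-en-1-yl)-6-(2-oxopropoxy)benzoic acid
Conditions: Pd(PPh3)4 (cat.), morpholine, THF, rt; then aq. citric acid
Reagents that add atoms: none
Why: Tsuji–Trost deallylation; zerovalent palladium ionises the allyl ester to a pi-allyl complex that morpholine captures, freeing the acid under near-neutral conditions so that the aryloxyacetone cannot close onto the ester to a benzofuranone.

Step 7
Reactants: 9 2-hydroxy-3-(3-methylbut-2-en-1-yl)-6-(2-oxopropoxy)benzoic acid; 10 ethyl 2,4-dioxopentanoate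
Product: 14 6-[2-(ethoxycarbonyl)-6-hydroxy-4-methylphenoxy]-2-hydroxy-3-(3-methylbut-2-en-1-yl)benzoic acid, via enaminone 11 (not isolated), via open-chain enedione 12 (not isolated), via cyclic aldol 13 (not isolated)
Conditions: 10 and pyrrolidine premixed in EtOH, rt; then 9, pyrrolidine, AcOH, 4 Å MS, 75 °C; 1 M HCl work-up
Reagents that add atoms: none
Why: Proposed new method: pyrrolidine should turn 10 at the keto group next to the ester into enaminone 11 (which also takes 10 out of its own self-condensation) and 9 into its enamine at the oxygen-bearing C1'; Mannich-type attack of C1' on the iminium carbon of protonated 11 and loss of pyrrolidine makes C1'–C6' and gives enedione 12, the C3' methyl (as enol or dienamine of the C2' ketone) then adds to the C4' carbonyl to make C3'–C4' in 13, and loss of water followed by enolisation of the cyclohexadienone gives phenol 14. The closest known reaction types are the Prelog-type [3+3] phenol synthesis from a ketone with two reactive alpha carbons and a 1,3-dicarbonyl compound, the classical self-condensation of acetopyruvate to 3-hydroxy-5-methylbenzoic acid and the cyclisation of hept-3-ene-2,6-diones (pyrylium pseudobases) to phenols; the crossed variant with an alpha-aryloxy methyl ketone as the three-carbon donor is not established. Ring B closes by a 6-(enolendo)-exo-trig aldol addition, and no stereocentre remains because the carbinol carbon of 13 becomes aromatic. The first bond must start from C1' and not from C3', which should follow from the known preference of alpha-oxygenated acetones to react at the oxygen-bearing carbon (amine-catalysed aldol reactions of alkoxyacetones, Friedländer and Pfitzinger reactions of aryloxyacetones) and from the known attack of amines and carbon nucleophiles at C2 of 2,4-dioxoesters. The ring closure must run from C3' to C4' and not from the terminal methyl of the former dioxoester to C2'; the C2' ketone can enolise only towards C3' and is a hindered, conjugated carbonyl, whereas C4' is an unhindered methyl ketone that the amine activates as an iminium and whose own enamine forms towards C5'. Ring A is carried as its pyrrolidinium carboxylate, which rules out Dieckmann-type closure to a benzofuranone and keeps acid and ester apart for step 8.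

Step 8
Reactants: 14 6-[2-(ethoxycarbonyl)-6-hydroxy-4-methylphenoxy]-2-hydroxy-3-(3-methylbut-2-en-1-yl)benzoic acid
Product: 15 2-hydroxy-6-[2-hydroxy-6-(hydroxymethyl)-4-methylphenoxy]-3-(3-methylbut-2-en-1-yl)benzoic acid
Conditions: LiHMDS (3 equiv), THF, 0 °C; then LiBH4, THF, 0 to 45 °C; 1 M HCl (0 °C) to pH 3
Reagents that add atoms: none
Why: Chemoselective borohydride reduction; LiBH4 reduces the aryl ethyl ester to the benzylic alcohol but leaves a lithium carboxylate untouched, and forming the lithium carboxylate and phenoxides with LiHMDS beforehand avoids protonolysis of borohydride to borane, which would hydroborate the prenyl alkene.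

**Compound list**

1 | 2,6-dihydroxybenzoic acid | O=C(O)c1c(O)cccc1O | starting material
2 | prop-2-en-1-yl 2,6-dihydroxybenzoate | C=CCOC(=O)c1c(O)cccc1O | intermediate
3 | 3-chloro-3-methylbut-1-yne | C#CC(C)(C)Cl | starting material
4 | prop-2-en-1-yl 2-hydroxy-6-[(2-methylbut-3-yn-2-yl)oxy]benzoate | C=CCOC(=O)c1c(O)cccc1OC(C)(C)C#C | intermediate
5 | chloroacetone | CC(=O)CCl | starting material
6 | prop-2-en-1-yl 2-[(2-methylbut-3-yn-2-yl)oxy]-6-(2-oxopropoxy)benzoate | C=CCOC(=O)c1c(OCC(C)=O)cccc1OC(C)(C)C#C | intermediate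
7 | prop-2-en-1-yl 2-[(2-methylbut-3-en-2-yl)oxy]-6-(2-oxopropoxy)benzoate | C=CCOC(=O)c1c(OCC(C)=O)cccc1OC(C)(C)C=C | intermediate
8 | prop-2-en-1-yl 2-hydroxy-3-(3-methylbut-2-en-1-yl)-6-(2-oxopropoxy)benzoate | C=CCOC(=O)c1c(OCC(C)=O)ccc(CC=C(C)C)c1O | intermediate
9 | 2-hydroxy-3-(3-methylbut-2-en-1-yl)-6-(2-oxopropoxy)benzoic acid | CC(C)=CCc1ccc(OCC(C)=O)c(C(=O)O)c1O | intermediate
10 | ethyl 2,4-dioxopentanoate | CCOC(=O)C(=O)CC(C)=O | starting material
11 | ethyl (2E)-4-oxo-2-(pyrrolidin-1-yl)pent-2-enoate | CCOC(=O)/C(=C\C(C)=O)N1CCCC1 | intermediate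
12 | 6-{[(3Z)-4-(ethoxycarbonyl)-2,6-dioxohept-3-en-3-yl]oxy}-2-hydroxy-3-(3-methylbut-2-en-1-yl)benzoic acid | CC(C)=CCc1ccc(O/C(C(C)=O)=C(/CC(C)=O)C(=O)OCC)c(C(=O)O)c1O | intermediate
13 | 6-{[2-(ethoxycarbonyl)-4-hydroxy-4-methyl-6-oxocyclohex-1-en-1-yl]oxy}-2-hydroxy-3-(3-methylbut-2-en-1-yl)benzoic acid (racemic carbinol) | CC(C)=CCc1ccc(OC2=C(C(=O)OCC)CC(C)(O)CC2=O)c(C(=O)O)c1O | intermediate
14 | 6-[2-(ethoxycarbonyl)-6-hydroxy-4-methylphenoxy]-2-hydroxy-3-(3-methylbut-2-en-1-yl)benzoic acid | CC(C)=CCc1ccc(Oc2c(O)cc(C)cc2C(=O)OCC)c(C(=O)O)c1O | intermediate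
15 | 2-hydroxy-6-[2-hydroxy-6-(hydroxymethyl)-4-methylphenoxy]-3-(3-methylbut-2-en-1-yl)benzoic acid | CC(C)=CCc1ccc(Oc2c(O)cc(C)cc2CO)c(C(=O)O)c1O | target

**Step count**

Total steps: 8. Longest linear sequence: 8 steps (1 to 15).

**Steps most likely to fail**

1. Step 7 (proposed new method). The dioxoester or its enaminone may condense with itself faster than with 9, or be cleaved by the amine in a retro-Claisen sense. The two three-carbon units may also pair the wrong way, either in the first bond (C3' instead of C1') or in the ring closure (terminal methyl of the dioxoester unit onto C2'), which would give regioisomeric phenols.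
 Fallback, setting out from 4 and returning at 15, with ring B made separately and joined by known aryl–oxygen bond formation: 2-fluoro-5-methylphenol is silylated (TIPSCl, imidazole, DMF) to (2-fluoro-5-methylphenoxy)tri(propan-2-yl)silane F1. Lithiation next to fluorine (s-BuLi, THF, −78 °C) and formylation with DMF should give 2-fluoro-5-methyl-3-{[tri(propan-2-yl)silyl]oxy}benzaldehyde F2. The silyl ether is exchanged for an allyl ether in one pot (CsF, allyl bromide, DMF) to give 2-fluoro-5-methyl-3-(prop-2-en-1-yloxy)benzaldehyde F3. The phenoxide of 4 displaces the fluoride ortho to the formyl group (Cs2CO3, DMSO, 80 °C; nucleophilic aromatic substitution) to give prop-2-en-1-yl 2-[2-formyl-4-methyl-6-(prop-2-en-1-yloxy)phenoxy]-6-[(2-methylbut-3-yn-2-yl)oxy]benzoate F4. Semi-hydrogenation as in step 4 gives prop-2-en-1-yl 2-[2-formyl-4-methyl-6-(prop-2-en-1-yloxy)phenoxy]-6-[(2-methylbut-3-en-2-yl)oxy]benzoate F5. Claisen rearrangement as in step 5 gives prop-2-en-1-yl 6-[2-formyl-4-methyl-6-(prop-2-en-1-yloxy)phenoxy]-2-hydroxy-3-(3-methylbut-2-en-1-yl)benzoate F6. NaBH4 (MeOH, 0 °C) reduces the formyl group to give prop-2-en-1-yl 2-hydroxy-6-[2-(hydroxymethyl)-4-methyl-6-(prop-2-en-1-yloxy)phenoxy]-3-(3-methylbut-2-en-1-yl)benzoate F7. Pd(PPh3)4 with morpholine then removes the allyl ester and the allyl ether together to give 15.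

2. Step 8. Incomplete salt formation would leave acidic protons that decompose LiBH4 to borane, leading to hydroboration of the prenyl alkene and reduction of the ring A carboxyl group. The poorly soluble trilithium salt may also be reduced only slowly.
 Fallback, setting out from 14 and returning at 15, in which the ring A acid is protected as a hindered ester instead of a salt: allyl bromide and KHCO3 in DMF give prop-2-en-1-yl 6-[2-(ethoxycarbonyl)-6-hydroxy-4-methylphenoxy]-2-hydroxy-3-(3-methylbut-2-en-1-yl)benzoate F8. The ring B ethyl ester is then reduced (LiHMDS, then LiBH4, THF) while the doubly ortho-substituted, phenoxide-deactivated ring A ester should resist, giving prop-2-en-1-yl 2-hydroxy-6-[2-hydroxy-6-(hydroxymethyl)-4-methylphenoxy]-3-(3-methylbut-2-en-1-yl)benzoate F9. Pd(PPh3)4 with morpholine frees the acid to give 15.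

3. Step 2. The hydrogen-bonded, weakly nucleophilic resorcylate may be etherified only slowly, a second etherification may occur, and chloride 3 may be lost by elimination.
 Fallback, setting out from 2 and returning at 8, with the prenyl group put on carbon directly instead of through ether formation and rearrangement: the sodium phenoxide of 2 is C-alkylated in a non-polar solvent (NaH, 1-bromo-3-methylbut-2-ene, toluene, 0 °C to rt) at C3, which is ortho to one hydroxyl and para to the other, to give prop-2-en-1-yl 2,6-dihydroxy-3-(3-methylbut-2-en-1-yl)benzoate F10. The less hindered C6 hydroxyl, not flanked by the prenyl group, is then alkylated with chloroacetone 5 (K2CO3, acetone) to give 8. Steps 2 to 5 are bypassed.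

**Further compounds**

F1 | step 7 | (2-fluoro-5-methylphenoxy)tri(propan-2-yl)silane | Cc1ccc(F)c(O[Si](C(C)C)(C(C)C)C(C)C)c1
F2 | step 7 | 2-fluoro-5-methyl-3-{[tri(propan-2-yl)silyl]oxy}benzaldehyde | Cc1cc(C=O)c(F)c(O[Si](C(C)C)(C(C)C)C(C)C)c1
F3 | step 7 | 2-fluoro-5-methyl-3-(prop-2-en-1-yloxy)benzaldehyde | Cc1cc(C=O)c(F)c(OCC=C)c1
F4 | step 7 | prop-2-en-1-yl 2-[2-formyl-4-methyl-6-(prop-2-en-1-yloxy)phenoxy]-6-[(2-methylbut-3-yn-2-yl)oxy]benzoate | C=CCOC(=O)c1c(Oc2c(C=O)cc(C)cc2OCC=C)cccc1OC(C)(C)C#C
F5 | step 7 | prop-2-en-1-yl 2-[2-formyl-4-methyl-6-(prop-2-en-1-yloxy)phenoxy]-6-[(2-methylbut-3-en-2-yl)oxy]benzoate | C=CCOC(=O)c1c(Oc2c(C=O)cc(C)cc2OCC=C)cccc1OC(C)(C)C=C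
F6 | step 7 | prop-2-en-1-yl 6-[2-formyl-4-methyl-6-(prop-2-en-1-yloxy)phenoxy]-2-hydroxy-3-(3-methylbut-2-en-1-yl)benzoate | C=CCOC(=O)c1c(Oc2c(C=O)cc(C)cc2OCC=C)ccc(CC=C(C)C)c1O
F7 | step 7 | prop-2-en-1-yl 2-hydroxy-6-[2-(hydroxymethyl)-4-methyl-6-(prop-2-en-1-yloxy)phenoxy]-3-(3-methylbut-2-en-1-yl)benzoate | C=CCOC(=O)c1c(Oc2c(CO)cc(C)cc2OCC=C)ccc(CC=C(C)C)c1O
F8 | step 8 | prop-2-en-1-yl 6-[2-(ethoxycarbonyl)-6-hydroxy-4-methylphenoxy]-2-hydroxy-3-(3-methylbut-2-en-1-yl)benzoate | C=CCOC(=O)c1c(Oc2c(O)cc(C)cc2C(=O)OCC)ccc(CC=C(C)C)c1O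
F9 | step 8 | prop-2-en-1-yl 2-hydroxy-6-[2-hydroxy-6-(hydroxymethyl)-4-methylphenoxy]-3-(3-methylbut-2-en-1-yl)benzoate | C=CCOC(=O)c1c(Oc2c(O)cc(C)cc2CO)ccc(CC=C(C)C)c1O
F10 | step 2 | prop-2-en-1-yl 2,6-dihydroxy-3-(3-methylbut-2-en-1-yl)benzoate | C=CCOC(=O)c1c(O)ccc(CC=C(C)C)c1O
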